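**Assumption:** bicyclic compounds are named with azulene numbering (C3 isopropyl carbon, C3a hydroxylated ring-fusion carbon, C6 methyl carbinol, C7 ester carbon, C8a methyl-bearing ring-fusion carbon). Hydroxy ester 1 is bought as the L-valine-derived (S)-enantiomer.

## Retrosynthetic overview

- The ester is made last by acylating the only secondary OH of a 3a,6,7-triol; the trans-6,7-diol comes from a cis-fused hexahydroazulen-3a-ol by OH-directed epoxidation and hydrolysis with inversion at C6.
- The seven-membered ring is formed last, by ring-closing metathesis of a 2-allyl-1-(3-methylbut-3-enyl)cyclopentanol, made by Grignard addition to a 2-allyl-2-methyl-5-isopropylcyclopentanone anti to isopropyl.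
- Key C–C bond: the allyl CH2–CH bond, from a ketone homoenolate (β-palladio ketone released by ring-opening of a bicyclo[3.1.0]hexan-1-ol) and vinyl bromide; the cyclopropanol fixes the quaternary carbon relative to isopropyl.
- The five-membered ring is formed first, together with the cyclopropane, by intramolecular Kulinkovich reaction of methyl (R)-2-isopropyl-5-methylhex-5-enoate.
- That ester comes from methyl (S)-2-hydroxy-3-methylbutanoate by triflation and displacement (inversion) with a homoallyl Grignard reagent, prepared once as a stock solution and used again for the ketone addition.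

## Route

**Step 1**
Reactants: 1 methyl (2S)-2-hydroxy-3-methylbutanoate
Product: 2 methyl (2S)-3-methyl-2-[(trifluoromethanesulfonyl)oxy]butanoate
Conditions: Tf2O (1.1 equiv), 2,6-lutidine (1.2 equiv), CH2Cl2, −78 to 0 °C; used at once in step 3
Reagents that add atoms: trifluoromethanesulfonic anhydride, O=S(=O)(OS(=O)(=O)C(F)(F)F)C(F)(F)F
Why: O-sulfonylation of the secondary alcohol breaks no bond at the stereocentre, so the (S) configuration is kept and the carbon is activated for substitution.

**Step 2**
Reactants: 3 4-bromo-2-methylbut-1-ene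
Product: 4 (3-methylbut-3-en-1-yl)magnesium bromide
Conditions: Mg turnings (1.2 equiv), I2 (cat.), THF, 40 °C; obtained as a titrated THF solution (about 0.8 M), kept under argon and drawn on in steps 3 and 6
Reagents that add atoms: magnesium, [Mg]
Why: Grignard reagent formation by insertion of magnesium into the primary C–Br bond gives a stable homoallylic organomagnesium stock solution, with no stereocentre involved.

**Step 3**
Reactants: 2 methyl (2S)-3-methyl-2-[(trifluoromethanesulfonyl)oxy]butanoate; 4 (3-methylbut-3-en-1-yl)magnesium bromide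
Product: 5 methyl (2R)-5-methyl-2-(propan-2-yl)hex-5-enoate
Conditions: 4 (1.5 equiv, THF solution from step 2), ZnCl2 (10 mol %), THF, 0 °C
Reagents that add atoms: none
Why: Zinc-catalysed sp3–sp3 Grignard cross-coupling of an α-triflyloxy ester (through a triorganozincate) is an SN2 displacement, so the centre is inverted and the isopropyl-bearing stereocentre of the target (C3, R) is set.

**Step 4**
Reactants: 5 methyl (2R)-5-methyl-2-(propan-2-yl)hex-5-enoate
Product: 6 (1S,2R,5R)-5-methyl-2-(propan-2-yl)bicyclo[3.1.0]hexan-1-ol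
Conditions: Ti(OiPr)4 (1.1 equiv), cyclopentylmagnesium chloride (4.5 equiv, added over 2 h), THF, 20 °C; then aq. NH4Cl
Reagents that add atoms: none
Why: Intramolecular Kulinkovich hydroxycyclopropanation (alkene–titanacyclopropane ligand exchange, then twofold addition to the ester) forms the cyclopentane and the cyclopropane at once, and the isopropyl group takes the exo position anti to the titanium-bearing CH2, so the cyclopropane methylene ends trans and the angular methyl cis to isopropyl.

**Step 5**
Reactants: 6 (1S,2R,5R)-5-methyl-2-(propan-2-yl)bicyclo[3.1.0]hexan-1-ol; 7 bromoethene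
Product: 8 (2R,5R)-2-methyl-5-(propan-2-yl)-2-(prop-2-en-1-yl)cyclopentan-1-one
Conditions: 7 (3 equiv, 1 M in THF), Pd(OAc)2 (5 mol %), XPhos (10 mol %), Cs2CO3 (2 equiv), toluene, 70 °C, sealed tube
Reagents that add atoms: none
Why: Palladium-catalysed ring-opening cross-coupling of a cyclopropanol, in which the palladium alkoxide undergoes β-carbon elimination at the less substituted C1–C6 bond to a β-palladio ketone (a ketone homoenolate with no β-hydrogen, the neighbouring carbon being quaternary) that couples with the vinyl electrophile, so the carbon β to the carbonyl reacts as a nucleophile and the quaternary centre set in step 4 is carried over unchanged.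

**Step 6**
Reactants: 8 (2R,5R)-2-methyl-5-(propan-2-yl)-2-(prop-2-en-1-yl)cyclopentan-1-one; 4 (3-methylbut-3-en-1-yl)magnesium bromide
Product: 9 (1S,2R,5R)-2-methyl-1-(3-methylbut-3-en-1-yl)-5-(propan-2-yl)-2-(prop-2-en-1-yl)cyclopentan-1-ol
Conditions: 4 (2.0 equiv, THF solution from step 2), LaCl3·2LiCl (1 equiv), THF, −20 to 0 °C; then aq. NH4Cl
Reagents that add atoms: none
Why: Lewis-acid-promoted Grignard 1,2-addition to the hindered ketone takes place on the face opposite the α-isopropyl and α-methyl groups (the face of the allyl chain), giving the tertiary alcohol with OH cis to methyl and isopropyl, while the lanthanum salt suppresses enolisation of the α-isopropyl centre.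

**Step 7**
Reactants: 9 (1S,2R,5R)-2-methyl-1-(3-methylbut-3-en-1-yl)-5-(propan-2-yl)-2-(prop-2-en-1-yl)cyclopentan-1-ol
Product: 10 (3R,3aS,8aR)-6,8a-dimethyl-3-(propan-2-yl)-2,3,4,5,8,8a-hexahydro-1H-azulen-3a-ol
Conditions: second-generation Grubbs catalyst RuCl2(=CHPh)(H2IMes)(PCy3) (5 mol %), CH2Cl2 (0.005 M), 40 °C
Reagents that add atoms: none
Why: Ring-closing metathesis of the two cis-disposed alkenyl chains closes the seven-membered ring as the trisubstituted cycloalkene, touching no stereocentre and giving the cis ring fusion that follows from the cis chains.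

**Step 8**
Reactants: 10 (3R,3aS,8aR)-6,8a-dimethyl-3-(propan-2-yl)-2,3,4,5,8,8a-hexahydro-1H-azulen-3a-ol
Product: 12 (3R,3aS,6R,7R,8aR)-6,8a-dimethyl-3-(propan-2-yl)decahydroazulene-3a,6,7-triol, via epoxide 11 (not isolated)
Conditions: VO(acac)2 (3 mol %), t-BuOOH (1.3 equiv), CH2Cl2, 0 to 20 °C; then THF/H2O (3:1), HClO4 (10 mol %), 0 °C
Reagents that add atoms: tert-butyl hydroperoxide, CC(C)(C)OO; water, O
Why: Vanadium-catalysed hydroxyl-directed epoxidation of the bishomoallylic tertiary alcohol delivers oxygen to the alkene face syn to the 3a-OH, and acid-catalysed epoxide hydrolysis then brings water in at the tertiary carbon C6 with inversion (the syn 3a-OH cannot reach the backside of either epoxide carbon), giving the trans-6,7-diol with 6R,7R configuration.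

**Step 9**
Reactants: 12 (3R,3aS,6R,7R,8aR)-6,8a-dimethyl-3-(propan-2-yl)decahydroazulene-3a,6,7-triol; 13 4-methoxybenzoyl chloride
Product: 14 (3R,3aS,6R,7R,8aR)-3a,6-dihydroxy-6,8a-dimethyl-3-(propan-2-yl)decahydroazulen-7-yl 4-methoxybenzoate
Conditions: 13 (1.2 equiv), Et3N (2 equiv), DMAP (10 mol %), CH2Cl2, 0 to 20 °C
Reagents that add atoms: none
Why: DMAP-catalysed acylation (nucleophilic catalysis) is selective for the only secondary hydroxyl, the two tertiary alcohols being unreactive, and no stereocentre changes.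

## Compound list

1 | methyl (2S)-2-hydroxy-3-methylbutanoate | CC(C)[C@H](O)C(=O)OC | starting material
2 | methyl (2S)-3-methyl-2-[(trifluoromethanesulfonyl)oxy]butanoate | CC(C)[C@H](OS(=O)(=O)C(F)(F)F)C(=O)OC | intermediate
3 | 4-bromo-2-methylbut-1-ene | C=C(C)CCBr | starting material
4 | (3-methylbut-3-en-1-yl)magnesium bromide (THF stock solution) | C=C(C)CC[Mg]Br | intermediate
5 | methyl (2R)-5-methyl-2-(propan-2-yl)hex-5-enoate | C=C(C)CC[C@H](C(C)C)C(=O)OC | intermediate
6 | (1S,2R,5R)-5-methyl-2-(propan-2-yl)bicyclo[3.1.0]hexan-1-ol (OH, angular methyl and isopropyl on one face, cyclopropane CH2 on the other) | C1[C@@]2(C)CC[C@H](C(C)C)[C@@]12O | intermediate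
7 | bromoethene (vinyl bromide) | C=CBr | starting material
8 | (2R,5R)-2-methyl-5-(propan-2-yl)-2-(prop-2-en-1-yl)cyclopentan-1-one (allyl trans to isopropyl) | C=CC[C@@]1(C)CC[C@H](C(C)C)C1=O | intermediate
9 | (1S,2R,5R)-2-methyl-1-(3-methylbut-3-en-1-yl)-5-(propan-2-yl)-2-(prop-2-en-1-yl)cyclopentan-1-ol | C=CC[C@@]1(C)CC[C@H](C(C)C)[C@@]1(O)CCC(C)=C | intermediate
10 | (3R,3aS,8aR)-6,8a-dimethyl-3-(propan-2-yl)-2,3,4,5,8,8a-hexahydro-1H-azulen-3a-ol | CC1=CC[C@@]2(C)CC[C@H](C(C)C)[C@@]2(O)CC1 | intermediate
11 | (3R,3aS,6S,7R,8aR)-6,7-epoxy-6,8a-dimethyl-3-(propan-2-yl)decahydroazulen-3a-ol (epoxide oxygen on the face of the 3a-OH) | C[C@@]12O[C@@H]1C[C@@]3(C)CC[C@H](C(C)C)[C@@]3(O)CC2 | intermediate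
12 | (3R,3aS,6R,7R,8aR)-6,8a-dimethyl-3-(propan-2-yl)decahydroazulene-3a,6,7-triol | O[C@@H]1C[C@@]2(C)CC[C@H](C(C)C)[C@@]2(O)CC[C@@]1(C)O | intermediate
13 | 4-methoxybenzoyl chloride | COc1ccc(cc1)C(Cl)=O | starting material
14 | (3R,3aS,6R,7R,8aR)-3a,6-dihydroxy-6,8a-dimethyl-3-(propan-2-yl)decahydroazulen-7-yl 4-methoxybenzoate | COc1ccc(C(=O)O[C@@H]2C[C@@]3(C)CC[C@H](C(C)C)[C@@]3(O)CC[C@@]2(C)O)cc1 | target

## Step count and risks

Total step count: 9. Longest linear sequence: 8 steps (1, 2, 5, 6, 8, 9, 10, 12, 14); step 2 is a side branch that supplies reagent 4 for steps 3 and 6.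

**Step 4 (Kulinkovich cyclopropanation).** Ligand exchange onto a 1,1-disubstituted alkene is slow, the ester is α-branched, and the exo/endo ratio for isopropyl is not guaranteed.
Fallback: set out from 5 and build the same cyclopropanol by Simmons–Smith chemistry. Ozonolysis (O3, CH2Cl2/MeOH, −78 °C; Me2S) gives methyl (2R)-5-oxo-2-(propan-2-yl)hexanoate F1. Titanium-induced keto ester coupling (TiCl3, LiAlH4, Et3N, DME, reflux; then 1 M HCl) closes the five-membered ring to (5R)-2-methyl-5-(propan-2-yl)cyclopentan-1-one F2. Kinetic enolisation on the less hindered methyl side (lithium diisopropylamide, Me3SiCl, THF, −78 °C) gives trimethyl{[(5R)-2-methyl-5-(propan-2-yl)cyclopent-1-en-1-yl]oxy}silane F3. Cyclopropanation with Et2Zn/CH2I2 (CH2Cl2, 0 °C) anti to the adjacent isopropyl group gives trimethyl{[(1S,2R,5R)-5-methyl-2-(propan-2-yl)bicyclo[3.1.0]hexan-1-yl]oxy}silane F4. K2CO3 in MeOH removes the silyl group and the route is rejoined at 6.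

**Step 5 (homoenolate cross-coupling).** The tertiary cyclopropanol is hindered, simple protonolysis to the 2,2-dimethyl ketone competes, and the carbonate base could slowly epimerise the α-isopropyl centre of 8.
Fallback: set out from 6 and use a stoichiometric zinc homoenolate instead of catalytic β-carbon elimination. N-Iodosuccinimide (CH2Cl2, 0 °C) opens the cyclopropanol at the CH2 carbon to (2S,5R)-2-(iodomethyl)-2-methyl-5-(propan-2-yl)cyclopentan-1-one F5. Zn dust with LiCl in THF converts it into {[(1S,3R)-1-methyl-2-oxo-3-(propan-2-yl)cyclopentyl]methyl}zinc iodide F6. Negishi coupling with 7 (Pd(PPh3)4, 5 mol %, THF, 50 °C) rejoins the route at 8.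

**Step 8 (epoxidation and hydrolysis).** The facial selectivity of the directed epoxidation in the flexible seven-membered ring is uncertain, and the acid step may open at C7 or let the 3a-OH capture a C6 cation.
Fallback: set out from 10 and build the trans-diol by dihydroxylation, oxidation and directed reduction. OsO4 (2 mol %) with N-methylmorpholine N-oxide (acetone/H2O, 20 °C) is expected to dihydroxylate the face opposite the angular methyl and 3a-OH, giving (3R,3aS,6R,7S,8aR)-6,8a-dimethyl-3-(propan-2-yl)decahydroazulene-3a,6,7-triol F7. Oxidation of its only secondary alcohol (SO3·pyridine, DMSO, Et3N, 0 °C) gives (3R,3aS,6R,8aR)-3a,6-dihydroxy-6,8a-dimethyl-3-(propan-2-yl)octahydroazulen-7(1H)-one F8. Hydroxyl-directed reduction with Me4NBH(OAc)3 (MeCN/AcOH, −20 °C) delivers hydride from the face of the C6 hydroxyl and rejoins the route at 12.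

## Further compounds

F1 | step 4 | methyl (2R)-5-oxo-2-(propan-2-yl)hexanoate | CC(=O)CC[C@H](C(C)C)C(=O)OC
F2 | step 4 | (5R)-2-methyl-5-(propan-2-yl)cyclopentan-1-one (mixture at C2) | CC1CC[C@H](C(C)C)C1=O
F3 | step 4 | trimethyl{[(5R)-2-methyl-5-(propan-2-yl)cyclopent-1-en-1-yl]oxy}silane | CC1=C(O[Si](C)(C)C)[C@@H](C(C)C)CC1
F4 | step 4 | trimethyl{[(1S,2R,5R)-5-methyl-2-(propan-2-yl)bicyclo[3.1.0]hexan-1-yl]oxy}silane | C1[C@@]2(C)CC[C@H](C(C)C)[C@@]12O[Si](C)(C)C
F5 | step 5 | (2S,5R)-2-(iodomethyl)-2-methyl-5-(propan-2-yl)cyclopentan-1-one | IC[C@@]1(C)CC[C@H](C(C)C)C1=O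
F6 | step 5 | {[(1S,3R)-1-methyl-2-oxo-3-(propan-2-yl)cyclopentyl]methyl}zinc iodide | I[Zn]C[C@@]1(C)CC[C@H](C(C)C)C1=O
F7 | step 8 | (3R,3aS,6R,7S,8aR)-6,8a-dimethyl-3-(propan-2-yl)decahydroazulene-3a,6,7-triol | O[C@H]1C[C@@]2(C)CC[C@H](C(C)C)[C@@]2(O)CC[C@@]1(C)O
F8 | step 8 | (3R,3aS,6R,8aR)-3a,6-dihydroxy-6,8a-dimethyl-3-(propan-2-yl)octahydroazulen-7(1H)-one | O=C1C[C@@]2(C)CC[C@H](C(C)C)[C@@]2(O)CC[C@@]1(C)O
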